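## Retrosynthetic overview

Atom labels: lactone ring O1, C2 (C=O), C3, C4 (OH), C5; side chain C1' (=C3) to C10' (CH2OH).

1. Target ⇐ its 10'-O-silyl ether ⇐ olefin cross-metathesis forming C3=C1' between an α-methylene-β-hydroxy-γ-lactone and a C12 dienol.
2. The C2'–C3' bond and the (R)-carbinol C3' of the dienol ⇐ [2,3]-Wittig rearrangement of a bis-allylic ether, which relays the C–O stereocentre of (S)-but-3-en-2-ol to C3'; the ether comes from geraniol by allylic oxidation, bromination and etherification.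
3. Methylene lactone ⇐ 2,3-O-isopropylidene-D-ribono-1,4-lactone (C4 and C5 bought): C5 oxidation and Wittig, SmI2 α-deoxygenation, Eschenmoser methylenation.
4. Ring order: the only ring, the γ-lactone, is bought with the ribonolactone and carried through; no ring is formed in the synthesis.

Assumption: (S)-but-3-en-2-ol and 2,3-O-isopropylidene-D-ribono-1,4-lactone are bought as single enantiomers.

## Route

**Step 1**
Reactants: 1 geraniol, (2E)-3,7-dimethylocta-2,6-dien-1-ol
Product: 2 tert-butyl{[(2E)-3,7-dimethylocta-2,6-dien-1-yl]oxy}dimethylsilane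
Conditions: TBSCl, imidazole, DMF, rt
Reagents that add atoms: tert-butyldimethylsilyl chloride, CC(C)(C)[Si](C)(C)Cl
Why: Silyl ether protection of the primary allylic alcohol masks O-10' against the alkoxide and alkyllithium used later, and no stereocentre is involved.

**Step 2**
Reactants: 2 tert-butyl{[(2E)-3,7-dimethylocta-2,6-dien-1-yl]oxy}dimethylsilane
Product: 3 (2E,6E)-8-[(tert-butyldimethylsilyl)oxy]-2,6-dimethylocta-2,6-dien-1-ol
Conditions: SeO2 (0.2 equiv), t-BuOOH (3 equiv), salicylic acid (0.1 equiv), CH2Cl2, rt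
Reagents that add atoms: tert-butyl hydroperoxide, CC(C)(C)OO (terminal oxidant); selenium dioxide, O=[Se]=O (catalytic oxygen carrier)
Why: Riley allylic oxidation (ene reaction, then [2,3]-shift of the allylseleninic acid) attacks the electron-rich terminal alkene at its (E)-methyl group and gives the (E)-allylic alcohol, while the 2,3-alkene is deactivated by its allylic silyloxy group.

**Step 3**
Reactants: 3 (2E,6E)-8-[(tert-butyldimethylsilyl)oxy]-2,6-dimethylocta-2,6-dien-1-ol
Product: 4 {[(2E,6E)-8-bromo-3,7-dimethylocta-2,6-dien-1-yl]oxy}(tert-butyl)dimethylsilane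
Conditions: CBr4, PPh3, CH2Cl2, 0 °C
Reagents that add atoms: carbon tetrabromide, BrC(Br)(Br)Br
Why: Appel bromination turns the primary allylic alcohol into the bromide under near-neutral conditions that keep the silyl ether and both alkene geometries.

**Step 4**
Reactants: 4 {[(2E,6E)-8-bromo-3,7-dimethylocta-2,6-dien-1-yl]oxy}(tert-butyl)dimethylsilane, 5 (2S)-but-3-en-2-ol
Product: 7 tert-butyl{[(2E,6E)-8-{[(2S)-but-3-en-2-yl]oxy}-3,7-dimethylocta-2,6-dien-1-yl]oxy}dimethylsilane, via sodium (2S)-but-3-en-2-olate 6 (not isolated)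
Conditions: NaH, THF, 0 °C; then 4, n-Bu4NI (cat.), 0 °C to rt
Reagents that add atoms: none
Why: Williamson ether synthesis by SN2 attack of the secondary alkoxide on the unhindered primary allylic bromide, which leaves the bought (S) C–O stereocentre untouched.

**Step 5**
Reactants: 7 tert-butyl{[(2E,6E)-8-{[(2S)-but-3-en-2-yl]oxy}-3,7-dimethylocta-2,6-dien-1-yl]oxy}dimethylsilane
Product: 9 (2E,6E,8R,10E)-1-[(tert-butyldimethylsilyl)oxy]-3,7-dimethyldodeca-2,6,10-trien-8-ol, via α-lithiated ether 8 (not isolated)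
Conditions: n-BuLi (1.5 equiv), THF, −78 °C, 4 h; H2O
Reagents that add atoms: none
Why: [2,3]-Wittig rearrangement: kinetic lithiation at the less substituted O–CH2 is followed by a suprafacial shift through a five-membered envelope (methyl pseudo-equatorial, alkenyl group exo) that forms the C2'–C3' bond and relays the (S) C–O centre to the (R) carbinol while that centre becomes an (E)-propenyl group.

**Step 6**
Reactants: 10 2,3-O-isopropylidene-D-ribono-1,4-lactone, (3aR,6R,6aR)-6-(hydroxymethyl)-2,2-dimethyldihydrofuro[3,4-d][1,3]dioxol-4(3aH)-one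
Product: 11 (3aR,4S,6aR)-2,2-dimethyl-6-oxotetrahydrofuro[3,4-d][1,3]dioxole-4-carbaldehyde (the C5 aldehyde of 10)
Conditions: Dess–Martin periodinane, CH2Cl2, rt
Reagents that add atoms: none
Why: Dess–Martin oxidation gives the aldehyde under non-basic conditions that spare the lactone, the acetonide and the α-stereocentre.

**Step 7**
Reactants: 11 (3aR,4S,6aR)-2,2-dimethyl-6-oxotetrahydrofuro[3,4-d][1,3]dioxole-4-carbaldehyde
Product: 12 (3aR,6R,6aR)-2,2-dimethyl-6-(2-methylprop-1-en-1-yl)dihydrofuro[3,4-d][1,3]dioxol-4(3aH)-one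
Conditions: i-PrPPh3+ I−, n-BuLi, THF, 0 °C; then 11, −78 °C to 0 °C
Reagents that add atoms: isopropyltriphenylphosphonium iodide, CC(C)[P+](c1ccccc1)(c1ccccc1)c1ccccc1.[I-]
Why: Wittig olefination with the non-stabilised isopropylidene ylide takes the aldehyde much faster than the lactone carbonyl at low temperature, and the side chain stays on the convex face so the D-ribo configuration is kept.

**Step 8**
Reactants: 12 (3aR,6R,6aR)-2,2-dimethyl-6-(2-methylprop-1-en-1-yl)dihydrofuro[3,4-d][1,3]dioxol-4(3aH)-one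
Product: 13 (4S,5R)-4-hydroxy-5-(2-methylprop-1-en-1-yl)oxolan-2-one
Conditions: SmI2 (3 equiv), THF, HOCH2CH2OH, rt
Reagents that add atoms: none
Why: SmI2 α-deoxygenation (ketyl formation, cleavage of the C–O bond α to the lactone carbonyl, protonation of the samarium enolate) removes O-2, and the resulting hemiketal loses acetone to free the C4 hydroxyl, with C4 and C5 untouched.

**Step 9**
Reactants: 13 (4S,5R)-4-hydroxy-5-(2-methylprop-1-en-1-yl)oxolan-2-one
Product: 17 (4S,5R)-4-hydroxy-3-methylidene-5-(2-methylprop-1-en-1-yl)oxolan-2-one, via dilithium alkoxide–enolate 14 (not isolated), via Mannich base 15 (not isolated), via methiodide 16 (not isolated)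
Conditions: LiN(i-Pr)2 (2.2 equiv), THF, −78 °C; CH2=NMe2+ I−, −78 °C to rt; H2O work-up; MeI, MeOH, rt; NaHCO3, H2O/CH2Cl2, rt
Reagents that add atoms: N,N-dimethylmethyleneiminium iodide (Eschenmoser's salt), C=[N+](C)C.[I-]
Why: The Fráter–Seebach-type alkoxide–enolate dianion (the alkoxide is too poor a leaving group for β-elimination) undergoes a Mannich reaction anti to O-4, and quaternisation then Hofmann-type elimination gives the α-methylene lactone, erasing the transient C3 centre.

**Step 10**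
Reactants: 9 (2E,6E,8R,10E)-1-[(tert-butyldimethylsilyl)oxy]-3,7-dimethyldodeca-2,6,10-trien-8-ol, 17 (4S,5R)-4-hydroxy-3-methylidene-5-(2-methylprop-1-en-1-yl)oxolan-2-one
Product: 18 (3E,4S,5R)-3-[(3R,4E,8E)-10-[(tert-butyldimethylsilyl)oxy]-3-hydroxy-4,8-dimethyldeca-4,8-dien-1-ylidene]-4-hydroxy-5-(2-methylprop-1-en-1-yl)oxolan-2-one
Conditions: second-generation Hoveyda–Grubbs catalyst RuCl2(H2IMes)(=CH-C6H4-2-O-i-Pr) (10 mol %), 2,6-dichloro-1,4-benzoquinone (10 mol %), 17 (2 equiv), CH2Cl2, 40 °C, argon sparge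
Reagents that add atoms: none
Why: Olefin cross-metathesis joins the disubstituted propenyl terminus of 9 to the non-dimerising methylene lactone (the trisubstituted alkenes are spectators, the quinone suppresses alkene migration) and expels propene, and the E-alkylidene lactone is the favoured isomer, with no stereocentre touched.

**Step 11**
Reactants: 18 (3E,4S,5R)-3-[(3R,4E,8E)-10-[(tert-butyldimethylsilyl)oxy]-3-hydroxy-4,8-dimethyldeca-4,8-dien-1-ylidene]-4-hydroxy-5-(2-methylprop-1-en-1-yl)oxolan-2-one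
Product: 19 (3E,4S,5R)-3-[(3R,4E,8E)-3,10-dihydroxy-4,8-dimethyldeca-4,8-dien-1-ylidene]-4-hydroxy-5-(2-methylprop-1-en-1-yl)oxolan-2-one
Conditions: HF·pyridine, pyridine, THF, 0 °C to rt
Reagents that add atoms: none
Why: Buffered fluoride desilylation cleaves the primary allylic TBS ether without isomerising the alkylidene lactone or ionising the allylic alcohols.

## Compound list

1 | geraniol, (2E)-3,7-dimethylocta-2,6-dien-1-ol | CC(C)=CCC/C(C)=C/CO | starting material
2 | tert-butyl{[(2E)-3,7-dimethylocta-2,6-dien-1-yl]oxy}dimethylsilane | CC(C)=CCC/C(C)=C/CO[Si](C)(C)C(C)(C)C | intermediate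
3 | (2E,6E)-8-[(tert-butyldimethylsilyl)oxy]-2,6-dimethylocta-2,6-dien-1-ol | OC/C(C)=C/CC/C(C)=C/CO[Si](C)(C)C(C)(C)C | intermediate
4 | {[(2E,6E)-8-bromo-3,7-dimethylocta-2,6-dien-1-yl]oxy}(tert-butyl)dimethylsilane | BrC/C(C)=C/CC/C(C)=C/CO[Si](C)(C)C(C)(C)C | intermediate
5 | (2S)-but-3-en-2-ol | C[C@H](O)C=C | starting material
6 | sodium (2S)-but-3-en-2-olate (formed in the flask) | C[C@H]([O-])C=C.[Na+] | intermediate
7 | tert-butyl{[(2E,6E)-8-{[(2S)-but-3-en-2-yl]oxy}-3,7-dimethylocta-2,6-dien-1-yl]oxy}dimethylsilane | C[C@H](OC/C(C)=C/CC/C(C)=C/CO[Si](C)(C)C(C)(C)C)C=C | intermediate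
8 | 7 lithiated at the O–CH2 carbon, C8 of the octadienyl chain (formed in the flask) | C[C@H](OC([Li])/C(C)=C/CC/C(C)=C/CO[Si](C)(C)C(C)(C)C)C=C | intermediate
9 | (2E,6E,8R,10E)-1-[(tert-butyldimethylsilyl)oxy]-3,7-dimethyldodeca-2,6,10-trien-8-ol | C/C=C/C[C@@H](O)/C(C)=C/CC/C(C)=C/CO[Si](C)(C)C(C)(C)C | intermediate
10 | 2,3-O-isopropylidene-D-ribono-1,4-lactone | O=C1O[C@H](CO)[C@H]2OC(C)(C)O[C@@H]12 | starting material
11 | (3aR,4S,6aR)-2,2-dimethyl-6-oxotetrahydrofuro[3,4-d][1,3]dioxole-4-carbaldehyde | O=C1O[C@H](C=O)[C@H]2OC(C)(C)O[C@@H]12 | intermediate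
12 | (3aR,6R,6aR)-2,2-dimethyl-6-(2-methylprop-1-en-1-yl)dihydrofuro[3,4-d][1,3]dioxol-4(3aH)-one | O=C1O[C@H](C=C(C)C)[C@H]2OC(C)(C)O[C@@H]12 | intermediate
13 | (4S,5R)-4-hydroxy-5-(2-methylprop-1-en-1-yl)oxolan-2-one | O=C1O[C@H](C=C(C)C)[C@@H](O)C1 | intermediate
14 | dilithium alkoxide–enolate of 13 (formed in the flask) | [Li+].[Li+].[O-]C1=C[C@H]([O-])[C@@H](C=C(C)C)O1 | intermediate
15 | (3S,4S,5R)-3-[(dimethylamino)methyl]-4-hydroxy-5-(2-methylprop-1-en-1-yl)oxolan-2-one (formed in the flask) | O=C1O[C@H](C=C(C)C)[C@@H](O)[C@@H]1CN(C)C | intermediate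
16 | {[(3S,4S,5R)-4-hydroxy-5-(2-methylprop-1-en-1-yl)-2-oxooxolan-3-yl]methyl}trimethylammonium iodide (formed in the flask) | O=C1O[C@H](C=C(C)C)[C@@H](O)[C@@H]1C[N+](C)(C)C.[I-] | intermediate
17 | (4S,5R)-4-hydroxy-3-methylidene-5-(2-methylprop-1-en-1-yl)oxolan-2-one | O=C1O[C@H](C=C(C)C)[C@@H](O)C1=C | intermediate
18 | (3E,4S,5R)-3-[(3R,4E,8E)-10-[(tert-butyldimethylsilyl)oxy]-3-hydroxy-4,8-dimethyldeca-4,8-dien-1-ylidene]-4-hydroxy-5-(2-methylprop-1-en-1-yl)oxolan-2-one | CC(C)=C[C@H]1OC(=O)/C(=C/C[C@@H](O)/C(C)=C/CC/C(C)=C/CO[Si](C)(C)C(C)(C)C)[C@@H]1O | intermediate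
19 | (3E,4S,5R)-3-[(3R,4E,8E)-3,10-dihydroxy-4,8-dimethyldeca-4,8-dien-1-ylidene]-4-hydroxy-5-(2-methylprop-1-en-1-yl)oxolan-2-one | CC(C)=C[C@H]1OC(=O)/C(=C/C[C@@H](O)/C(C)=C/CC/C(C)=C/CO)[C@@H]1O | target

## Step count and risks

Total steps: 11. Longest linear sequence: 7 (steps 1, 2, 3, 4, 5, 10, 11); the lactone branch is steps 6–9.

**Step 5 ([2,3]-Wittig rearrangement).** Risks are competing lithiation next to the silyl ether, some [1,2]-shift, and incomplete exo preference of the alkenyl group, which would lower the transfer of chirality. Any (8S)-alcohol carried on becomes a separable diastereomer after step 10. The fallback changes the carbanion-stabilising group from alkenyl to alkynyl; it sets out from 2 and returns at 9. Ozonolysis of the terminal alkene of 2 alone (O3, pyridine, CH2Cl2, −78 °C; Me2S) gives (E)-6-[(tert-butyldimethylsilyl)oxy]-4-methylhex-4-enal F1. Ohira–Bestmann homologation (dimethyl (1-diazo-2-oxopropyl)phosphonate, K2CO3, MeOH) gives tert-butyldimethyl{[(2E)-3-methylhept-2-en-6-yn-1-yl]oxy}silane F2. Alcohol 5 is converted (paraformaldehyde, Me3SiCl) into (3S)-3-(chloromethoxy)but-1-ene F3, which alkylates the lithium acetylide of F2 (n-BuLi, THF) to tert-butyl{[(2E)-8-{[(2S)-but-3-en-2-yl]oxy}-3-methyloct-2-en-6-yn-1-yl]oxy}dimethylsilane F4. n-BuLi at −78 °C lithiates only the much more acidic propargylic O–CH2, and the [2,3]-Wittig shift gives (2E,8R,10E)-1-[(tert-butyldimethylsilyl)oxy]-3-methyldodeca-2,10-dien-6-yn-8-ol F5. Alkoxide-directed anti-carbomagnesiation (MeMgBr, CuI cat., THF; H2O) places the methyl on C7 and the chain trans to the carbinol, which gives 9.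

**Step 10 (cross-metathesis).** The methylene lactone is a hindered, electron-poor 1,1-disubstituted alkene, the E/Z ratio may be modest, and the isobutenyl group could engage slowly. The fallback makes the metathesis intramolecular; it sets out from 9 and 17 and returns at 19. Sequential silylation (i-Pr2SiCl2, imidazole, CH2Cl2; 17 first, then 9) gives the diisopropylsilylene-bridged bis-ether of O-4 of 17 and O-8 of 9 F6. Ring-closing metathesis (second-generation Hoveyda–Grubbs catalyst RuCl2(H2IMes)(=CH-C6H4-2-O-i-Pr), toluene, 80 °C, high dilution) gives the eight-membered cyclic silyl bis-ether F7. Its new C3=C1' bond is cis within the ring, which is the required E geometry. HF·pyridine then removes the tether and the TBS group together and gives 19.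

**Step 7 (Wittig on the α-alkoxy aldehyde).** The basic ylide may epimerise C4 of the sugar, trigger β-elimination of the acetonide oxygen, or attack the lactone. The fallback avoids a phosphorus ylide; it sets out from 11 and returns at 12. Lombardo methylenation (Zn, CH2Br2, TiCl4, THF/CH2Cl2, 0 °C), which is non-basic, gives (3aR,6R,6aR)-6-ethenyl-2,2-dimethyldihydrofuro[3,4-d][1,3]dioxol-4(3aH)-one F8. Cross-metathesis with 2-methylbut-2-ene (second-generation Grubbs catalyst RuCl2(=CHPh)(H2IMes)(PCy3), 40 °C) installs the 2-methylprop-1-enyl group and gives 12.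

## Further compounds

F1 | step 5 | (E)-6-[(tert-butyldimethylsilyl)oxy]-4-methylhex-4-enal | O=CCC/C(C)=C/CO[Si](C)(C)C(C)(C)C
F2 | step 5 | tert-butyldimethyl{[(2E)-3-methylhept-2-en-6-yn-1-yl]oxy}silane | C#CCC/C(C)=C/CO[Si](C)(C)C(C)(C)C
F3 | step 5 | (3S)-3-(chloromethoxy)but-1-ene | C[C@H](OCCl)C=C
F4 | step 5 | tert-butyl{[(2E)-8-{[(2S)-but-3-en-2-yl]oxy}-3-methyloct-2-en-6-yn-1-yl]oxy}dimethylsilane | C[C@H](OCC#CCC/C(C)=C/CO[Si](C)(C)C(C)(C)C)C=C
F5 | step 5 | (2E,8R,10E)-1-[(tert-butyldimethylsilyl)oxy]-3-methyldodeca-2,10-dien-6-yn-8-ol | C/C=C/C[C@@H](O)C#CCC/C(C)=C/CO[Si](C)(C)C(C)(C)C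
F6 | step 10 | diisopropylsilylene-bridged bis-ether of O-4 of 17 and O-8 of 9 | CC(C)=C[C@H]1OC(=O)C(=C)[C@@H]1O[Si](C(C)C)(C(C)C)O[C@H](C/C=C/C)/C(C)=C/CC/C(C)=C/CO[Si](C)(C)C(C)(C)C
F7 | step 10 | eight-membered cyclic diisopropylsilyl bis-ether of 18 (O-4 and O-3' bridged, C3=C1' in the ring) | CC(C)=C[C@H]1OC(=O)/C(=C/C[C@@H](O2)/C(C)=C/CC/C(C)=C/CO[Si](C)(C)C(C)(C)C)[C@@H]1O[Si]2(C(C)C)C(C)C
F8 | step 7 | (3aR,6R,6aR)-6-ethenyl-2,2-dimethyldihydrofuro[3,4-d][1,3]dioxol-4(3aH)-one | O=C1O[C@H](C=C)[C@H]2OC(C)(C)O[C@@H]12
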